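The tridepside is cut at the O–C4 bond of the ester that links central ring B to the methyl ester ring C. One copper-mediated Chan–Lam coupling joins the carboxylate oxygen of the complete ring A–ring B acid to C4 of a ring C boronic acid. The step exploits two features. C1 of ring B is crowded by its C2 methoxy and C6 methyl groups, so its carbonyl is better not attacked. C4 of ring C is the only C–H of a 6-methylsalicylate with hydrogen on both sides, so steric C–H borylation places boron there. Both phenols (C2 of ring A, C2 of ring C) are methoxymethyl ethers, so one acid step ends the route.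

Key step: step 9

Remarks on the design
- Assumption: orcylaldehyde (1) and methyl 2-hydroxy-6-methylbenzoate (8) are bought as catalogue compounds. The target has no stereocentre.
- The ring A phenol carries the same methoxymethyl acetal as the ring C phenol, not a benzyl ether. No hydrogenolysis is then needed and the endgame is a single deprotection. Any acetal lost during the coupling converges on the target in the last step.
- Ring B needs no protecting group: orcylaldehyde is acylated at O4, methylated at O2 and then oxidised to the acid.
- The pinacol boronate is cleaved in the borylation flask, so ring C takes two steps.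

Step 1
Reactants: 1 2,4-dihydroxy-6-methylbenzaldehyde (orcylaldehyde)
Product: 2 2-hydroxy-4-methoxy-6-methylbenzaldehyde
Conditions: MeI (1.05 equiv), K2CO3 (1.0 equiv), acetone, rt
Reagents that add atoms: iodomethane, CI
Why: Williamson ether synthesis: the C4 hydroxyl (para to the formyl group) is the more acidic, free phenol, whereas the C2 hydroxyl is held in a hydrogen bond to the formyl oxygen, so one equivalent of MeI should methylate O4 only.

Step 2
Reactants: 2 2-hydroxy-4-methoxy-6-methylbenzaldehyde
Product: 3 4-methoxy-2-(methoxymethoxy)-6-methylbenzaldehyde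
Conditions: MOMCl, i-Pr2NEt, CH2Cl2, 0 °C → rt
Reagents that add atoms: chloromethyl methyl ether, COCCl
Why: Methoxymethyl ether formation (O-alkylation with an α-chloro ether): the oxocarbenium-like electrophile is reactive enough to alkylate the hydrogen-bonded C2 phenol under amine base, and the aldehyde is inert to these conditions.

Step 3
Reactants: 3 4-methoxy-2-(methoxymethoxy)-6-methylbenzaldehyde
Product: 4 4-methoxy-2-(methoxymethoxy)-6-methylbenzoic acid
Conditions: NaClO2, NaH2PO4, 2-methyl-2-butene, t-BuOH/THF/H2O, 0 °C → rt; work-up at pH 3–4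
Reagents that add atoms: sodium chlorite, [Na+].[O-]Cl=O
Why: Pinnick oxidation: chlorous acid adds to the formyl group and fragments to the acid, 2-methyl-2-butene removes HOCl before it can chlorinate the electron-rich ring, and the phosphate buffer is mild enough for the methoxymethyl ether.

Step 4
Reactants: 4 4-methoxy-2-(methoxymethoxy)-6-methylbenzoic acid; 1 2,4-dihydroxy-6-methylbenzaldehyde (1.2 equiv)
Product: 5 4-formyl-3-hydroxy-5-methylphenyl 4-methoxy-2-(methoxymethoxy)-6-methylbenzoate
Conditions: DCC, DMAP (0.3 equiv), CH2Cl2, 0 °C → rt
Reagents that add atoms: none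
Why: Steglich esterification: the acylpyridinium derived from 4 should acylate the free C4 hydroxyl of 1 selectively, because the C2 hydroxyl is hydrogen-bonded to the formyl group and the doubly ortho-substituted acyl donor is too bulky to reach it.

Step 5
Reactants: 5 4-formyl-3-hydroxy-5-methylphenyl 4-methoxy-2-(methoxymethoxy)-6-methylbenzoate
Product: 6 4-formyl-3-methoxy-5-methylphenyl 4-methoxy-2-(methoxymethoxy)-6-methylbenzoate
Conditions: MeI (2 equiv), K2CO3 (1.5 equiv), DMF, rt
Reagents that add atoms: iodomethane, CI
Why: Williamson ether synthesis: K2CO3 in DMF deprotonates the ring B phenol and MeI caps it, while the aryl ester should survive because its carbonyl carbon is shielded by the ortho methoxymethoxy and methyl groups of ring A.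

Step 6
Reactants: 6 4-formyl-3-methoxy-5-methylphenyl 4-methoxy-2-(methoxymethoxy)-6-methylbenzoate
Product: 7 2-methoxy-4-{[4-methoxy-2-(methoxymethoxy)-6-methylbenzoyl]oxy}-6-methylbenzoic acid
Conditions: NaClO2, NaH2PO4, 2-methyl-2-butene, t-BuOH/THF/H2O, 0 °C → rt; work-up at pH 3–4
Reagents that add atoms: sodium chlorite, [Na+].[O-]Cl=O
Why: Pinnick oxidation: the method is selective for the formyl group, tolerates its two ortho substituents, and the buffered medium should leave the aryl ester and the methoxymethyl ether untouched.

Step 7
Reactants: 8 methyl 2-hydroxy-6-methylbenzoate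
Product: 9 methyl 2-(methoxymethoxy)-6-methylbenzoate
Conditions: MOMCl, i-Pr2NEt, CH2Cl2, 0 °C → reflux
Reagents that add atoms: chloromethyl methyl ether, COCCl
Why: Methoxymethyl ether formation: the salicylate phenol, although hydrogen-bonded to the ester, is alkylated by the reactive α-chloro ether under amine base, and the acetal adds no aromatic C–H that could compete in the next step.

Step 8
Reactants: 9 methyl 2-(methoxymethoxy)-6-methylbenzoate; 10 bis(pinacolato)diboron (0.6 equiv)
Product: 12 [4-(methoxycarbonyl)-3-(methoxymethoxy)-5-methylphenyl]boronic acid, via aryl pinacol boronate 11 (not isolated)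
Conditions: [Ir(OMe)(cod)]2 (1.5 mol %), 4,4'-di-tert-butyl-2,2'-bipyridine (3 mol %), THF, 80 °C; then NaIO4, aq. NH4OAc, THF/H2O, rt
Reagents that add atoms: water, O (the two B–OH oxygens; boron comes from reactant 10)
Why: Iridium-catalysed aromatic C–H borylation (Ishiyama–Miyaura–Hartwig) followed by periodate cleavage of the pinacol ester: the bulky tris(boryl) trivalent iridium catalyst should only reach C4, the single ring C–H of 9 with hydrogen on both flanks, and NaIO4 then destroys the pinacol released by hydrolysis at near-neutral pH, which spares the methyl ester and the acetal.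

Step 9
Reactants: 7 2-methoxy-4-{[4-methoxy-2-(methoxymethoxy)-6-methylbenzoyl]oxy}-6-methylbenzoic acid; 12 [4-(methoxycarbonyl)-3-(methoxymethoxy)-5-methylphenyl]boronic acid (2 equiv)
Product: 13 methyl 4-[(2-methoxy-4-{[4-methoxy-2-(methoxymethoxy)-6-methylbenzoyl]oxy}-6-methylbenzoyl)oxy]-2-(methoxymethoxy)-6-methylbenzoate
Conditions: Cu(OTf)2 (0.4 equiv), urea (1 equiv), 4 Å MS, EtOAc, 60 °C, open to air
Reagents that add atoms: none
Why: This is a Chan–Lam oxidative O-arylation of a carboxylic acid, a known copper coupling of arylboronic acids with benzoic acids. The carboxylate of 7 binds divalent copper, the aryl group of 12 passes from boron to copper, oxidation by a second divalent copper centre or by air gives a trivalent copper aryl carboxylate, and reductive elimination forms the O–C4 bond of ring C, after which air returns monovalent copper to the divalent state. No ring is closed and no stereocentre is created. Site selectivity is fixed by the position of boron at C4 of ring C, and chemoselectivity by the two methoxymethyl ethers, which leave the carboxylate as the only acidic O–H nucleophile offered to copper. Because ring B reacts through its carboxylate oxygen, the crowding of its carbonyl carbon by the C2 methoxy and C6 methyl groups does not matter, and the boron-bearing carbon has no ortho substituent. A triflate salt is chosen because an acetate counter-ion would itself be O-arylated, and urea serves as ligand and as buffer for the triflic acid released.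

Step 10
Reactants: 13 methyl 4-[(2-methoxy-4-{[4-methoxy-2-(methoxymethoxy)-6-methylbenzoyl]oxy}-6-methylbenzoyl)oxy]-2-(methoxymethoxy)-6-methylbenzoate
Product: 14 methyl 2-hydroxy-4-[(4-{[2-hydroxy-4-methoxy-6-methylbenzoyl]oxy}-2-methoxy-6-methylbenzoyl)oxy]-6-methylbenzoate (target, CNP0357736.0)
Conditions: HCl (4 M in dioxane, 5 equiv), MeOH (10 equiv), CH2Cl2, 0 °C → rt
Reagents that add atoms: none
Why: Acid-catalysed acetal cleavage (methoxymethyl ether solvolysis): both aryl acetals are exchanged onto methanol as dimethoxymethane, each freed phenol being stabilised by a hydrogen bond to its ortho carbonyl, while the two inter-ring esters are shielded by 2,6-disubstitution and exchange at the methyl ester is degenerate.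

Compound list
1 | 2,4-dihydroxy-6-methylbenzaldehyde (orcylaldehyde) | Cc1cc(O)cc(O)c1C=O | starting material
2 | 2-hydroxy-4-methoxy-6-methylbenzaldehyde | COc1cc(C)c(C=O)c(O)c1 | intermediate
3 | 4-methoxy-2-(methoxymethoxy)-6-methylbenzaldehyde | COCOc1cc(OC)cc(C)c1C=O | intermediate
4 | 4-methoxy-2-(methoxymethoxy)-6-methylbenzoic acid | COCOc1cc(OC)cc(C)c1C(=O)O | intermediate
5 | 4-formyl-3-hydroxy-5-methylphenyl 4-methoxy-2-(methoxymethoxy)-6-methylbenzoate | COCOc1cc(OC)cc(C)c1C(=O)Oc1cc(C)c(C=O)c(O)c1 | intermediate
6 | 4-formyl-3-methoxy-5-methylphenyl 4-methoxy-2-(methoxymethoxy)-6-methylbenzoate | COCOc1cc(OC)cc(C)c1C(=O)Oc1cc(C)c(C=O)c(OC)c1 | intermediate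
7 | 2-methoxy-4-{[4-methoxy-2-(methoxymethoxy)-6-methylbenzoyl]oxy}-6-methylbenzoic acid | COCOc1cc(OC)cc(C)c1C(=O)Oc1cc(C)c(C(=O)O)c(OC)c1 | intermediate
8 | methyl 2-hydroxy-6-methylbenzoate | COC(=O)c1c(C)cccc1O | starting material
9 | methyl 2-(methoxymethoxy)-6-methylbenzoate | COCOc1cccc(C)c1C(=O)OC | intermediate
10 | bis(pinacolato)diboron | CC1(C)OB(B2OC(C)(C)C(C)(C)O2)OC1(C)C | starting material
11 | methyl 2-(methoxymethoxy)-6-methyl-4-(4,4,5,5-tetramethyl-1,3,2-dioxaborolan-2-yl)benzoate | COCOc1cc(B2OC(C)(C)C(C)(C)O2)cc(C)c1C(=O)OC | intermediate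
12 | [4-(methoxycarbonyl)-3-(methoxymethoxy)-5-methylphenyl]boronic acid | COCOc1cc(B(O)O)cc(C)c1C(=O)OC | intermediate
13 | methyl 4-[(2-methoxy-4-{[4-methoxy-2-(methoxymethoxy)-6-methylbenzoyl]oxy}-6-methylbenzoyl)oxy]-2-(methoxymethoxy)-6-methylbenzoate | COC(=O)c1c(C)cc(OC(=O)c2c(C)cc(OC(=O)c3c(C)cc(OC)cc3OCOC)cc2OC)cc1OCOC | intermediate
14 | methyl 2-hydroxy-4-[(4-{[2-hydroxy-4-methoxy-6-methylbenzoyl]oxy}-2-methoxy-6-methylbenzoyl)oxy]-6-methylbenzoate | COC(=O)c1c(C)cc(OC(=O)c2c(C)cc(OC(=O)c3c(C)cc(OC)cc3O)cc2OC)cc1O | target

Total step count: 10. Longest linear sequence: 8 steps (steps 1–6, 9 and 10); ring C joins after 2 steps (steps 7 and 8).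

Steps most likely to fail

1. Step 9. Transmetalation of the electron-poor aryl group from boron to copper may be slow, so that protodeboronation, homocoupling and hydroxylation of the boronic acid outrun C–O bond formation. Acetal loss under the Lewis acidic copper salt could also expose a phenol to arylation. The fallback sets out from 12 (with 7) and comes back at 13. Boronic acid 12 would be oxidised (30% H2O2, NaHCO3, THF/H2O, 0 °C → rt) to methyl 4-hydroxy-2-(methoxymethoxy)-6-methylbenzoate F1. This phenol would then be acylated by acid 7 in a Steglich esterification (DCC, DMAP, CH2Cl2, rt) to give 13. The ester bond is then made by acyl transfer at the crowded ring B carbonyl, the classical depside construction, instead of by aryl transfer to oxygen.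

2. Step 4. Site selection between the two phenols of 1 may be incomplete (acylation at O2 or at both oxygens), the crowded acid may be diverted to the N-acylurea, and the base of step 5 may then cause acyl transfer. The fallback sets out from 1 and comes back at 6, so it replaces steps 4 and 5. Orcylaldehyde 1 would be protected at O4 (MOMCl 1.05 equiv, i-Pr2NEt, CH2Cl2, 0 °C) to give 2-hydroxy-4-(methoxymethoxy)-6-methylbenzaldehyde F2. Methylation at O2 (MeI, K2CO3, DMF, rt) would give 2-methoxy-4-(methoxymethoxy)-6-methylbenzaldehyde F3. Removal of the acetal (2 M aq. HCl, THF, 40 °C) would give 4-hydroxy-2-methoxy-6-methylbenzaldehyde F4. This single phenol would be esterified with acid 4 (DCC, DMAP, CH2Cl2) to give 6.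

3. Step 10. Once the ring A phenol is free, acid-catalysed methanolysis of the inter-ring aryl esters may set in, since depsides with an ortho-hydroxy acyl ring are prone to alcoholysis. The liberated methoxymethyl cation may also alkylate the electron-rich ring A. The fallback sets out from 13 and comes back at 14. It avoids protic acid and alcohol by silyl transfer: TMSOTf with 2,2'-bipyridyl in CH2Cl2 at 0 °C should convert both aryl acetals into silyl ethers, giving methyl 4-[(2-methoxy-4-{[4-methoxy-6-methyl-2-(trimethylsilyloxy)benzoyl]oxy}-6-methylbenzoyl)oxy]-6-methyl-2-(trimethylsilyloxy)benzoate F5. The methoxymethyl units are held as bipyridinium salts, and addition of water at rt would hydrolyse F5 to 14.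

Further compounds
F1 | step 9 | methyl 4-hydroxy-2-(methoxymethoxy)-6-methylbenzoate | COCOc1cc(O)cc(C)c1C(=O)OC
F2 | step 4 | 2-hydroxy-4-(methoxymethoxy)-6-methylbenzaldehyde | COCOc1cc(C)c(C=O)c(O)c1
F3 | step 4 | 2-methoxy-4-(methoxymethoxy)-6-methylbenzaldehyde | COCOc1cc(C)c(C=O)c(OC)c1
F4 | step 4 | 4-hydroxy-2-methoxy-6-methylbenzaldehyde | COc1cc(O)cc(C)c1C=O
F5 | step 10 | methyl 4-[(2-methoxy-4-{[4-methoxy-6-methyl-2-(trimethylsilyloxy)benzoyl]oxy}-6-methylbenzoyl)oxy]-6-methyl-2-(trimethylsilyloxy)benzoate | COC(=O)c1c(C)cc(OC(=O)c2c(C)cc(OC(=O)c3c(C)cc(OC)cc3O[Si](C)(C)C)cc2OC)cc1O[Si](C)(C)C
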